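**Retrosynthetic overview**
- Target ⇒ macrocyclic allylic alcohol + 3-methylbut-2-enoic anhydride; the primary allylic alcohol is carried as a silyl ether until the last step.
- Eleven-membered carbocycle (second and last ring formed) ⇒ acyclic alkyne/epoxy aldehyde, closed at the carbinol–alkene bond by nickel-catalysed reductive alkyne–aldehyde coupling, which also sets the E-alkene and the carbinol centre.
- Acyclic chain ⇒ East aldehyde + West ester-stabilised ylide, joined by an E-selective Wittig reaction that builds the trisubstituted alkene.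
- East aldehyde ⇒ pent-1-en-4-yne, ethynyltrimethylsilane and 2-methylbut-3-en-2-ol: carboalumination, copper-catalysed enantioselective SN2′ alkynylation (quaternary centre), cross-metathesis.
- West ylide ⇒ 5-bromo-2-methylpent-2-ene + ethyl bromoacetate: allylic oxidation, Sharpless epoxidation (oxirane, first ring formed), ylide alkylation.

Assumption: in the two ligand-controlled steps (3 and 20) the ligand antipode that gives the drawn configuration is used; names are systematic (12-oxabicyclo[9.1.0]dodecane numbering for the macrocycle).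

**Step 1**
Reactants: 1 pent-1-en-4-yne
Product: 3 (2E)-3-methylhexa-2,5-dien-1-ol, via alkenylalane 2 (not isolated)
Conditions: Me3Al (2 equiv), Cp2ZrCl2 (20 mol %), CH2Cl2, 0 °C to rt; then n-BuLi, THF, −78 °C; (CH2O)n, −78 °C to rt
Reagents that add atoms: trimethylaluminium, C[Al](C)C; formaldehyde (as paraformaldehyde), C=O
Why: Negishi zirconium-catalysed carboalumination adds methyl and aluminium syn across the terminal alkyne (methyl to the internal carbon, isolated alkene untouched), and the alkenylalanate is hydroxymethylated with retention to give the E-trisubstituted allylic alcohol.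

**Step 2**
Reactants: 3 (2E)-3-methylhexa-2,5-dien-1-ol
Product: 4 diethyl (2E)-3-methylhexa-2,5-dien-1-yl phosphate
Conditions: ClP(O)(OEt)2, Et3N, DMAP (10 mol %), CH2Cl2, 0 °C to rt
Reagents that add atoms: diethyl chlorophosphate, CCOP(=O)(Cl)OCC
Why: Standard O-phosphorylation of a primary allylic alcohol gives the allylic electrophile without transposition.

**Step 3**
Reactants: 4 diethyl (2E)-3-methylhexa-2,5-dien-1-yl phosphate; 5 ethynyltrimethylsilane
Product: 7 [(3S)-3-ethenyl-3-methylhex-5-en-1-yn-1-yl]trimethylsilane, via alkynylalane 6 (not isolated)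
Conditions: 5, i-Bu2AlH, Et3N (5 mol %), hexanes/THF, rt (gives 6); then 4, CuCl2·2H2O (5 mol %), chiral sulfonate-bearing imidazolinium salt [1-(2,6-diisopropylphenyl)-3-(2-sulfonatophenyl)-4,5-diphenyl-4,5-dihydroimidazolium type] (5.5 mol %), THF, −30 °C
Reagents that add atoms: none
Why: Copper-catalysed enantioselective allylic substitution (SN2′) with an alkynylaluminium: the sulfonate-bridged NHC–copper complex delivers the alkynyl group to one face of the γ-carbon of the E-trisubstituted phosphate, creating the (S)-quaternary centre and the vinyl group.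

**Step 4**
Reactants: 7 [(3S)-3-ethenyl-3-methylhex-5-en-1-yn-1-yl]trimethylsilane; 8 2-methylbut-3-en-2-ol
Product: 9 (3E,6S)-6-ethenyl-2,6-dimethyl-8-(trimethylsilyl)oct-3-en-7-yn-2-ol
Conditions: 8 (5 equiv), second-generation Grubbs catalyst (H2IMes)(PCy3)Cl2Ru=CHPh (5 mol %), CH2Cl2, 40 °C
Reagents that add atoms: none
Why: Olefin cross-metathesis engages only the monosubstituted allyl alkene (the vinyl group on the quaternary carbon and the silylalkyne are inert), and the bulky tertiary carbinol partner gives the E-alkene.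

**Step 5**
Reactants: 9 (3E,6S)-6-ethenyl-2,6-dimethyl-8-(trimethylsilyl)oct-3-en-7-yn-2-ol
Product: 12 (3S,5E)-3-ethynyl-3,7-dimethyloct-5-ene-1,7-diol, via alkylborane 10 (not isolated), via silylalkyne diol 11 (not isolated)
Conditions: 9-BBN (2.5 equiv), THF, 0 °C to rt; then NaOH, H2O2, H2O, 0 °C to rt; then K2CO3, MeOH, rt
Reagents that add atoms: hydrogen peroxide, OO
Why: Anti-Markovnikov hydroboration–oxidation with 9-BBN selects the terminal vinyl group over the hindered internal alkene and the silylalkyne (one equivalent is consumed by the tertiary hydroxyl), and K2CO3/MeOH then removes the alkynyl silyl group in the same flask without touching the stereocentre.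

**Step 6**
Reactants: 12 (3S,5E)-3-ethynyl-3,7-dimethyloct-5-ene-1,7-diol
Product: 13 (3S,5E)-3-ethynyl-7-hydroxy-3,7-dimethyloct-5-enal
Conditions: Dess–Martin periodinane, pyridine, CH2Cl2, 0 °C to rt
Reagents that add atoms: none
Why: Dess–Martin oxidation converts the primary alcohol to the aldehyde; the tertiary alcohol cannot be oxidised and the quaternary β-carbon rules out epimerisation.

**Step 7**
Reactants: 14 5-bromo-2-methylpent-2-ene
Product: 15 (2E)-5-bromo-2-methylpent-2-en-1-ol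
Conditions: SeO2 (20 mol %), t-BuOOH (2 equiv), salicylic acid (10 mol %), CH2Cl2, rt
Reagents that add atoms: tert-butyl hydroperoxide, CC(C)(C)OO (terminal oxygen source, relayed through SeO2)
Why: Sharpless catalytic SeO2 allylic oxidation (ene reaction, then [2,3]-shift) hydroxylates the E-methyl group at the more substituted alkene terminus.

**Step 8**
Reactants: 15 (2E)-5-bromo-2-methylpent-2-en-1-ol
Product: 16 [(2S,3S)-3-(2-bromoethyl)-2-methyloxiran-2-yl]methanol
Conditions: Ti(OiPr)4 (10 mol %), L-(+)-diethyl tartrate (12 mol %), t-BuOOH (2 equiv, in decane), 4 Å molecular sieves, CH2Cl2, −20 °C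
Reagents that add atoms: tert-butyl hydroperoxide, CC(C)(C)OO
Why: Sharpless asymmetric epoxidation with L-(+)-diethyl tartrate delivers oxygen to the face of the E-2-methyl allylic alcohol that gives the (2S,3S)-epoxy alcohol, setting both oxirane stereocentres.

**Step 9**
Reactants: 16 [(2S,3S)-3-(2-bromoethyl)-2-methyloxiran-2-yl]methanol
Product: 17 {[(2S,3S)-3-(2-bromoethyl)-2-methyloxiran-2-yl]methoxy}triethylsilane
Conditions: Et3SiCl, imidazole, CH2Cl2, 0 °C
Reagents that add atoms: chlorotriethylsilane, CC[Si](Cl)(CC)CC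
Why: Routine silylation of the primary alcohol masks it for the ylide chemistry and the later ester reduction.

**Step 10**
Reactants: 17 {[(2S,3S)-3-(2-bromoethyl)-2-methyloxiran-2-yl]methoxy}triethylsilane
Product: 18 triethyl{[(2S,3S)-3-(2-iodoethyl)-2-methyloxiran-2-yl]methoxy}silane
Conditions: NaI, NaHCO3, acetone, reflux
Reagents that add atoms: sodium iodide, [Na+].[I-]
Why: Finkelstein exchange (SN2 at the primary carbon) gives the more reactive iodide under neutral conditions that spare the epoxide.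

**Step 11**
Reactants: 19 ethyl bromoacetate
Product: 20 (2-ethoxy-2-oxoethyl)triphenylphosphonium bromide
Conditions: PPh3, toluene, rt
Reagents that add atoms: triphenylphosphine, c1ccc(cc1)P(c1ccccc1)c1ccccc1
Why: SN2 quaternisation of triphenylphosphine by the α-bromo ester; the salt precipitates.

**Step 12**
Reactants: 20 (2-ethoxy-2-oxoethyl)triphenylphosphonium bromide
Product: 21 ethyl (triphenylphosphoranylidene)acetate
Conditions: NaOH (aq), CH2Cl2, rt
Reagents that add atoms: none
Why: Deprotonation of the acidic phosphonium salt gives the isolable ester-stabilised ylide.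

**Step 13**
Reactants: 18 triethyl{[(2S,3S)-3-(2-iodoethyl)-2-methyloxiran-2-yl]methoxy}silane; 21 ethyl (triphenylphosphoranylidene)acetate
Product: 23 ethyl 4-[(2S,3S)-3-methyl-3-{[(triethylsilyl)oxy]methyl}oxiran-2-yl]-2-(triphenylphosphoranylidene)butanoate, via phosphonium iodide 22 (not isolated)
Conditions: 21 (2.2 equiv), MeCN, 70 °C
Reagents that add atoms: none
Why: C-alkylation of the stabilised ylide by the primary iodide, then transylidation by the second equivalent of 21, gives the α-substituted ylide under near-neutral conditions that the epoxide and silyl ether tolerate.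

**Step 14**
Reactants: 24 3-methylbut-2-enoic acid (two molecules per molecule of product)
Product: 25 3-methylbut-2-enoic anhydride
Conditions: 24 (2.0 equiv), DCC (1.0 equiv), CH2Cl2, 0 °C to rt; filter off the urea
Reagents that add atoms: 3-methylbut-2-enoic acid (the second molecule of 24), CC(C)=CC(=O)O
Why: Carbodiimide-mediated dehydration, in which one acid molecule adds to DCC to give the O-acylisourea and the second acid molecule attacks it to give the symmetric anhydride and dicyclohexylurea; the anhydride is a clean acyl donor that avoids the deconjugation seen with the acid chloride.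

**Step 15**
Reactants: 13 (3S,5E)-3-ethynyl-7-hydroxy-3,7-dimethyloct-5-enal; 23 ethyl 4-[(2S,3S)-3-methyl-3-{[(triethylsilyl)oxy]methyl}oxiran-2-yl]-2-(triphenylphosphoranylidene)butanoate
Product: 26 ethyl (2E,5S,7E)-5-ethynyl-9-hydroxy-5,9-dimethyl-2-{2-[(2S,3S)-3-methyl-3-{[(triethylsilyl)oxy]methyl}oxiran-2-yl]ethyl}deca-2,7-dienoate
Conditions: toluene, 90 °C
Reagents that add atoms: none
Why: Wittig olefination with an α-substituted ester-stabilised ylide is E-selective (ester trans to the aldehyde-derived chain), which fixes the geometry of the trisubstituted alkene.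

**Step 16**
Reactants: 26 ethyl (2E,5S,7E)-5-ethynyl-9-hydroxy-5,9-dimethyl-2-{2-[(2S,3S)-3-methyl-3-{[(triethylsilyl)oxy]methyl}oxiran-2-yl]ethyl}deca-2,7-dienoate
Product: 27 (2E,5S,7E)-5-ethynyl-5,9-dimethyl-2-{2-[(2S,3S)-3-methyl-3-{[(triethylsilyl)oxy]methyl}oxiran-2-yl]ethyl}deca-2,7-diene-1,9-diol
Conditions: i-Bu2AlH (4 equiv), CH2Cl2, −78 °C
Reagents that add atoms: none
Why: i-Bu2AlH 1,2-reduction of the enoate at −78 °C gives the allylic alcohol while the epoxide, silyl ether and alkyne are inert.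

**Step 17**
Reactants: 27 (2E,5S,7E)-5-ethynyl-5,9-dimethyl-2-{2-[(2S,3S)-3-methyl-3-{[(triethylsilyl)oxy]methyl}oxiran-2-yl]ethyl}deca-2,7-diene-1,9-diol
Product: 28 (3E,6S,8E)-9-({[tert-butyl(diphenyl)silyl]oxy}methyl)-6-ethynyl-2,6-dimethyl-11-[(2S,3S)-3-methyl-3-{[(triethylsilyl)oxy]methyl}oxiran-2-yl]undeca-3,8-dien-2-ol
Conditions: t-BuPh2SiCl, imidazole, DMF, 0 °C to rt
Reagents that add atoms: tert-butyl(chloro)diphenylsilane, CC(C)(C)[Si](Cl)(c1ccccc1)c1ccccc1
Why: The bulky silyl chloride protects only the primary allylic alcohol; the tertiary alcohol does not react.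

**Step 18**
Reactants: 28 (3E,6S,8E)-9-({[tert-butyl(diphenyl)silyl]oxy}methyl)-6-ethynyl-2,6-dimethyl-11-[(2S,3S)-3-methyl-3-{[(triethylsilyl)oxy]methyl}oxiran-2-yl]undeca-3,8-dien-2-ol
Product: 29 (3E,6S,8E)-9-({[tert-butyl(diphenyl)silyl]oxy}methyl)-6-ethynyl-11-[(2S,3S)-3-(hydroxymethyl)-3-methyloxiran-2-yl]-2,6-dimethylundeca-3,8-dien-2-ol
Conditions: HF·pyridine, pyridine, THF, 0 °C
Reagents that add atoms: none
Why: Buffered HF·pyridine cleaves the primary triethylsilyl ether much faster than the tert-butyldiphenylsilyl ether and leaves the epoxide intact.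

**Step 19**
Reactants: 29 (3E,6S,8E)-9-({[tert-butyl(diphenyl)silyl]oxy}methyl)-6-ethynyl-11-[(2S,3S)-3-(hydroxymethyl)-3-methyloxiran-2-yl]-2,6-dimethylundeca-3,8-dien-2-ol
Product: 30 (2R,3S)-3-[(3E,6S,8E)-3-({[tert-butyl(diphenyl)silyl]oxy}methyl)-6-ethynyl-10-hydroxy-6,10-dimethylundeca-3,8-dien-1-yl]-2-methyloxirane-2-carbaldehyde
Conditions: Dess–Martin periodinane, pyridine, CH2Cl2, 0 °C
Reagents that add atoms: none
Why: Dess–Martin oxidation gives the α,β-epoxy aldehyde, which has no α-hydrogen and so cannot epimerise.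

**Step 20**
Reactants: 30 (2R,3S)-3-[(3E,6S,8E)-3-({[tert-butyl(diphenyl)silyl]oxy}methyl)-6-ethynyl-10-hydroxy-6,10-dimethylundeca-3,8-dien-1-yl]-2-methyloxirane-2-carbaldehyde
Product: 32 (1S,2R,3E,5S,7E,11S)-8-({[tert-butyl(diphenyl)silyl]oxy}methyl)-5-[(2E)-4-hydroxy-4-methylpent-2-en-1-yl]-1,5-dimethyl-12-oxabicyclo[9.1.0]dodeca-3,7-dien-2-ol, via macrocyclic triethylsilyl ether 31 (not isolated)
Conditions: Ni(cod)2 (20 mol %), chiral imidazolinium tetrafluoroborate [(4R,5R)-1,3-bis(2-methylphenyl)-4,5-diphenyl-4,5-dihydroimidazolium BF4] (22 mol %), KOt-Bu (22 mol %), Et3SiH (5 equiv), THF, rt, syringe-pump addition of 30 (final 2 mM); then HF·pyridine, pyridine, 0 °C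
Reagents that add atoms: none
Why: Proposed new method: zerovalent-nickel/chiral-NHC-catalysed endo-selective reductive macrocyclisation of a terminal alkyne onto an α,β-epoxy aldehyde to close an 11-membered ring — alkyne and aldehyde undergo oxidative cyclisation at nickel to an oxanickelacyclopentene with C–C bond formation at the unsubstituted alkyne carbon (the adjacent quaternary centre blocks bonding at the internal carbon), σ-bond metathesis of Ni–O with Et3SiH and C–H reductive elimination then give the silyl ether with syn delivery of H and C (hence the E-alkene), and the C2-symmetric NHC directs the alkenyl carbon to the Re face of the aldehyde, in the conformer with the epoxide C–O bond anti to the forming bond, to set the (R)-carbinol; the closest known reactions are nickel/NHC/silane macrocyclisations of terminal alkynyl aldehydes (larger rings, no epoxide) and intermolecular asymmetric aldehyde–alkyne reductive couplings, and buffered HF·pyridine then frees the secondary alcohol in the same flask.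

**Step 21**
Reactants: 32 (1S,2R,3E,5S,7E,11S)-8-({[tert-butyl(diphenyl)silyl]oxy}methyl)-5-[(2E)-4-hydroxy-4-methylpent-2-en-1-yl]-1,5-dimethyl-12-oxabicyclo[9.1.0]dodeca-3,7-dien-2-ol; 25 3-methylbut-2-enoic anhydride
Product: 33 (1R,2R,3E,5S,7E,11S)-8-({[tert-butyl(diphenyl)silyl]oxy}methyl)-5-[(2E)-4-hydroxy-4-methylpent-2-en-1-yl]-1,5-dimethyl-12-oxabicyclo[9.1.0]dodeca-3,7-dien-2-yl 3-methylbut-2-enoate
Conditions: 25 (3 equiv), DMAP, Et3N, CH2Cl2, 0 °C to rt
Reagents that add atoms: none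
Why: DMAP-catalysed acylation esterifies the secondary allylic alcohol with retention at the carbinol carbon, while the tertiary alcohol is too hindered to react.

**Step 22**
Reactants: 33 (1R,2R,3E,5S,7E,11S)-8-({[tert-butyl(diphenyl)silyl]oxy}methyl)-5-[(2E)-4-hydroxy-4-methylpent-2-en-1-yl]-1,5-dimethyl-12-oxabicyclo[9.1.0]dodeca-3,7-dien-2-yl 3-methylbut-2-enoate
Product: 34 (1R,2R,3E,5S,7E,11S)-8-(hydroxymethyl)-5-[(2E)-4-hydroxy-4-methylpent-2-en-1-yl]-1,5-dimethyl-12-oxabicyclo[9.1.0]dodeca-3,7-dien-2-yl 3-methylbut-2-enoate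
Conditions: Bu4NF, AcOH, THF, 0 °C to rt
Reagents that add atoms: none
Why: Fluoride desilylation, buffered with acetic acid to prevent acyl migration and epoxide opening, releases the primary allylic alcohol.

**Compound list**
1 | pent-1-en-4-yne | C=CCC#C | starting material
2 | dimethyl[(1E)-2-methylpenta-1,4-dien-1-yl]alumane (not isolated) | C[Al](C)/C=C(\C)CC=C | intermediate
3 | (2E)-3-methylhexa-2,5-dien-1-ol | OC/C=C(\C)CC=C | intermediate
4 | diethyl (2E)-3-methylhexa-2,5-dien-1-yl phosphate | CCOP(=O)(OCC)OC/C=C(\C)CC=C | intermediate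
5 | ethynyltrimethylsilane | C#C[Si](C)(C)C | starting material
6 | bis(2-methylpropyl)[(trimethylsilyl)ethynyl]alumane (not isolated) | CC(C)C[Al](CC(C)C)C#C[Si](C)(C)C | intermediate
7 | [(3S)-3-ethenyl-3-methylhex-5-en-1-yn-1-yl]trimethylsilane | C[Si](C)(C)C#C[C@@](C)(CC=C)C=C | intermediate
8 | 2-methylbut-3-en-2-ol | CC(C)(O)C=C | starting material
9 | (3E,6S)-6-ethenyl-2,6-dimethyl-8-(trimethylsilyl)oct-3-en-7-yn-2-ol | C[Si](C)(C)C#C[C@@](C)(C/C=C/C(C)(C)O)C=C | intermediate
10 | (3E,6R)-8-(9-borabicyclo[3.3.1]nonan-9-yl)-2,6-dimethyl-6-[(trimethylsilyl)ethynyl]oct-3-en-2-ol (not isolated; descriptor R only because the boron-bearing arm ranks below the alkenyl arm, spatial arrangement as in 9) | C[Si](C)(C)C#C[C@@](C)(C/C=C/C(C)(C)O)CCB1C2CCCC1CCC2 | intermediate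
11 | (3S,5E)-3,7-dimethyl-3-[(trimethylsilyl)ethynyl]oct-5-ene-1,7-diol (not isolated) | C[Si](C)(C)C#C[C@@](C)(C/C=C/C(C)(C)O)CCO | intermediate
12 | (3S,5E)-3-ethynyl-3,7-dimethyloct-5-ene-1,7-diol | C#C[C@@](C)(C/C=C/C(C)(C)O)CCO | intermediate
13 | (3S,5E)-3-ethynyl-7-hydroxy-3,7-dimethyloct-5-enal | C#C[C@@](C)(C/C=C/C(C)(C)O)CC=O | intermediate
14 | 5-bromo-2-methylpent-2-ene | CC(C)=CCCBr | starting material
15 | (2E)-5-bromo-2-methylpent-2-en-1-ol | OC/C(C)=C/CCBr | intermediate
16 | [(2S,3S)-3-(2-bromoethyl)-2-methyloxiran-2-yl]methanol | BrCC[C@@H]1O[C@]1(CO)C | intermediate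
17 | {[(2S,3S)-3-(2-bromoethyl)-2-methyloxiran-2-yl]methoxy}triethylsilane | BrCC[C@@H]1O[C@]1(CO[Si](CC)(CC)CC)C | intermediate
18 | triethyl{[(2S,3S)-3-(2-iodoethyl)-2-methyloxiran-2-yl]methoxy}silane | ICC[C@@H]1O[C@]1(CO[Si](CC)(CC)CC)C | intermediate
19 | ethyl bromoacetate | BrCC(=O)OCC | starting material
20 | (2-ethoxy-2-oxoethyl)triphenylphosphonium bromide | CCOC(=O)C[P+](c1ccccc1)(c1ccccc1)c1ccccc1.[Br-] | intermediate
21 | ethyl (triphenylphosphoranylidene)acetate | CCOC(=O)C=P(c1ccccc1)(c1ccccc1)c1ccccc1 | intermediate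
22 | {1-ethoxy-4-[(2S,3S)-3-methyl-3-{[(triethylsilyl)oxy]methyl}oxiran-2-yl]-1-oxobutan-2-yl}triphenylphosphonium iodide (not isolated) | CCOC(=O)C(CC[C@@H]1O[C@]1(CO[Si](CC)(CC)CC)C)[P+](c2ccccc2)(c2ccccc2)c2ccccc2.[I-] | intermediate
23 | ethyl 4-[(2S,3S)-3-methyl-3-{[(triethylsilyl)oxy]methyl}oxiran-2-yl]-2-(triphenylphosphoranylidene)butanoate | CCOC(=O)C(CC[C@@H]1O[C@]1(CO[Si](CC)(CC)CC)C)=P(c2ccccc2)(c2ccccc2)c2ccccc2 | intermediate
24 | 3-methylbut-2-enoic acid | CC(C)=CC(=O)O | starting material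
25 | 3-methylbut-2-enoic anhydride | CC(C)=CC(=O)OC(=O)C=C(C)C | intermediate
26 | ethyl (2E,5S,7E)-5-ethynyl-9-hydroxy-5,9-dimethyl-2-{2-[(2S,3S)-3-methyl-3-{[(triethylsilyl)oxy]methyl}oxiran-2-yl]ethyl}deca-2,7-dienoate | C#C[C@@](C)(C/C=C/C(C)(C)O)C/C=C(/C(=O)OCC)CC[C@@H]1O[C@]1(CO[Si](CC)(CC)CC)C | intermediate
27 | (2E,5S,7E)-5-ethynyl-5,9-dimethyl-2-{2-[(2S,3S)-3-methyl-3-{[(triethylsilyl)oxy]methyl}oxiran-2-yl]ethyl}deca-2,7-diene-1,9-diol | C#C[C@@](C)(C/C=C/C(C)(C)O)C/C=C(/CO)CC[C@@H]1O[C@]1(CO[Si](CC)(CC)CC)C | intermediate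
28 | (3E,6S,8E)-9-({[tert-butyl(diphenyl)silyl]oxy}methyl)-6-ethynyl-2,6-dimethyl-11-[(2S,3S)-3-methyl-3-{[(triethylsilyl)oxy]methyl}oxiran-2-yl]undeca-3,8-dien-2-ol | C#C[C@@](C)(C/C=C/C(C)(C)O)C/C=C(/CO[Si](c1ccccc1)(c1ccccc1)C(C)(C)C)CC[C@@H]1O[C@]1(CO[Si](CC)(CC)CC)C | intermediate
29 | (3E,6S,8E)-9-({[tert-butyl(diphenyl)silyl]oxy}methyl)-6-ethynyl-11-[(2S,3S)-3-(hydroxymethyl)-3-methyloxiran-2-yl]-2,6-dimethylundeca-3,8-dien-2-ol | C#C[C@@](C)(C/C=C/C(C)(C)O)C/C=C(/CO[Si](c1ccccc1)(c1ccccc1)C(C)(C)C)CC[C@@H]1O[C@]1(CO)C | intermediate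
30 | (2R,3S)-3-[(3E,6S,8E)-3-({[tert-butyl(diphenyl)silyl]oxy}methyl)-6-ethynyl-10-hydroxy-6,10-dimethylundeca-3,8-dien-1-yl]-2-methyloxirane-2-carbaldehyde | C#C[C@@](C)(C/C=C/C(C)(C)O)C/C=C(/CO[Si](c1ccccc1)(c1ccccc1)C(C)(C)C)CC[C@@H]1O[C@]1(C=O)C | intermediate
31 | {[(1R,2R,3E,5S,7E,11S)-8-({[tert-butyl(diphenyl)silyl]oxy}methyl)-5-[(2E)-4-hydroxy-4-methylpent-2-en-1-yl]-1,5-dimethyl-12-oxabicyclo[9.1.0]dodeca-3,7-dien-2-yl]oxy}triethylsilane (not isolated) | CC[Si](CC)(CC)O[C@@H]1/C=C/[C@@](C)(C/C=C/C(C)(C)O)C/C=C(/CO[Si](c3ccccc3)(c3ccccc3)C(C)(C)C)CC[C@@H]2O[C@]21C | intermediate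
32 | (1S,2R,3E,5S,7E,11S)-8-({[tert-butyl(diphenyl)silyl]oxy}methyl)-5-[(2E)-4-hydroxy-4-methylpent-2-en-1-yl]-1,5-dimethyl-12-oxabicyclo[9.1.0]dodeca-3,7-dien-2-ol (C-1 reads S only because the free hydroxyl lowers the CIP rank of C-2; spatial arrangement as in 34) | O[C@@H]1/C=C/[C@@](C)(C/C=C/C(C)(C)O)C/C=C(/CO[Si](c3ccccc3)(c3ccccc3)C(C)(C)C)CC[C@@H]2O[C@]21C | intermediate
33 | (1R,2R,3E,5S,7E,11S)-8-({[tert-butyl(diphenyl)silyl]oxy}methyl)-5-[(2E)-4-hydroxy-4-methylpent-2-en-1-yl]-1,5-dimethyl-12-oxabicyclo[9.1.0]dodeca-3,7-dien-2-yl 3-methylbut-2-enoate | CC(C)=CC(=O)O[C@@H]1/C=C/[C@@](C)(C/C=C/C(C)(C)O)C/C=C(/CO[Si](c3ccccc3)(c3ccccc3)C(C)(C)C)CC[C@@H]2O[C@]21C | intermediate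
34 | (1R,2R,3E,5S,7E,11S)-8-(hydroxymethyl)-5-[(2E)-4-hydroxy-4-methylpent-2-en-1-yl]-1,5-dimethyl-12-oxabicyclo[9.1.0]dodeca-3,7-dien-2-yl 3-methylbut-2-enoate | CC(C)=CC(=O)O[C@@H]1/C=C/[C@@](C)(C/C=C/C(C)(C)O)C/C=C(/CO)CC[C@@H]2O[C@]21C | target

**Step count**
Total step count: 22 (East fragment, steps 1–6; West fragment, steps 7–10 and 13; ylide reagent, steps 11–12; anhydride, step 14; joint sequence, steps 15–22).
Longest linear sequence: 14 steps (1–6, then 15–22).

**Three steps most likely to fail**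

Step 20 (the proposed nickel macrocyclisation). The risks are exo instead of endo cyclisation, insertion of zerovalent nickel into the epoxide C–O bond, plain hydrosilylation or oligomerisation of the aldehyde, and poor control of the new carbinol centre.

Step 3 (copper-catalysed SN2′ alkynylation). The catalyst must tell methyl from allyl at the γ-carbon, so the enantiomeric ratio may be moderate, and some SN2 product is possible. The fallback sets out from 3 and comes back at 7. Sharpless epoxidation of 3 with D-(−)-diethyl tartrate gives the epoxy alcohol F1. Et2Al–C≡C–SiMe3 (from 5, n-BuLi and Et2AlCl; toluene, 0 °C) opens the epoxide at the fully substituted carbon with inversion to give the diol F2. NaIO4 cleavage gives the α-quaternary aldehyde F3. Methylenation with Ph3P=CH2 returns 7 as the same (S)-enantiomer.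

Step 13 (ylide alkylation). C-alkylation by an unactivated primary iodide is slow, and iodide may open the epoxide at 70 °C. The fallback sets out from 18 (with 19 and 13) and comes back at 26. Arbuzov reaction of 19 with P(OEt)3 gives triethyl phosphonoacetate F4. Its sodium salt (NaH, DMF, 50 °C) is alkylated by 18 under basic conditions, which are safe for the epoxide, to give the phosphonate F5. Horner–Wadsworth–Emmons reaction of F5 with aldehyde 13 (LiCl, DBU, MeCN) gives the enoate 26 after chromatographic removal of the Z-isomer, which bypasses 23 and step 15.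

**Further compounds**
F1 | step 3 | [(2R,3R)-3-methyl-3-(prop-2-en-1-yl)oxiran-2-yl]methanol | OC[C@H]1O[C@]1(C)CC=C
F2 | step 3 | (2S,3R)-3-methyl-3-(prop-2-en-1-yl)-5-(trimethylsilyl)pent-4-yne-1,2-diol | C[Si](C)(C)C#C[C@@](C)(CC=C)[C@H](O)CO
F3 | step 3 | (2R)-2-methyl-2-(prop-2-en-1-yl)-4-(trimethylsilyl)but-3-ynal | C[Si](C)(C)C#C[C@@](C)(CC=C)C=O
F4 | step 13 | ethyl (diethoxyphosphoryl)acetate | CCOC(=O)CP(=O)(OCC)OCC
F5 | step 13 | ethyl 2-(diethoxyphosphoryl)-4-[(2S,3S)-3-methyl-3-{[(triethylsilyl)oxy]methyl}oxiran-2-yl]butanoate (both C-2 epimers) | CCOC(=O)C(CC[C@@H]1O[C@]1(CO[Si](CC)(CC)CC)C)P(=O)(OCC)OCC
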